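**Retrosynthetic overview**
- The plan rests on ring B. Its O1 and C4 are attached to two adjacent carbons of ring A (C8a and C4a), so the unit O1–C8a–C4a–C4 is a masked o-quinone methide. Quaternary C2 (CH3 plus the C1'–C8' chain) together with C3 maps onto an alkene CH2=C(CH3)R.
- Disconnections: the C7 hydroxyl goes back to its TBS ether. O1–C2 and C3–C4 are then cut together (retro hetero-Diels–Alder), which opens the dihydropyran ring and removes the only stereocentre, C2.
- The diene half is a salicyl alcohol, made from 2,4-dihydroxy-6-methylbenzaldehyde by silylation of the C4 hydroxyl and reduction of the formyl group.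
- The 2π half is the complete trienoate. C7'=C8' (Z) comes from a Still–Gennari olefination and the terminal C=CH2 from a Wittig methylenation. C3'=C4' (E) is bought with geranylacetone, whose isopropylidene end is cut off through the epoxide.
- Ring order: the arene (ring A) is purchased, and the dihydropyran (ring B) is the only ring formed, in the key step.

Key step: step 8

Assumption: geranylacetone is used as the pure (E)-isomer, and step 8 is written for the hand of the acid that delivers (2R), to be identified in a first run.

**Step 1**
Reactants: 1 2,4-dihydroxy-6-methylbenzaldehyde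
Product: 2 4-(tert-butyldimethylsilyloxy)-2-hydroxy-6-methylbenzaldehyde
Conditions: TBSCl (1.05 equiv), imidazole (2 equiv), CH2Cl2, 0 °C
Reagents that add atoms: tert-butyldimethylsilyl chloride, CC(C)(C)[Si](C)(C)Cl
Why: Silyl ether formation is regioselective because the C2 hydroxyl is locked in a hydrogen bond to the formyl oxygen and is crowded by it, so one equivalent of TBSCl should take only the free and more acidic C4 hydroxyl.

**Step 2**
Reactants: 2 4-(tert-butyldimethylsilyloxy)-2-hydroxy-6-methylbenzaldehyde
Product: 3 5-(tert-butyldimethylsilyloxy)-2-(hydroxymethyl)-3-methylphenol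
Conditions: NaBH4, THF/EtOH, 0 °C, short contact; pH 7 phosphate buffer quench
Reagents that add atoms: none
Why: Borohydride reduction of an aryl aldehyde is fast at 0 °C, and the short contact time and neutral quench should spare the aryl silyl ether and keep the electron-rich benzylic alcohol from ionising.

**Step 3**
Reactants: 4 (E)-geranylacetone, (5E)-6,10-dimethylundeca-5,9-dien-2-one
Product: 5 (5E)-8-(3,3-dimethyloxiran-2-yl)-6-methyloct-5-en-2-one (racemic)
Conditions: mCPBA (1.0 equiv), CH2Cl2, −10 to 0 °C
Reagents that add atoms: 3-chloroperbenzoic acid, O=C(OO)c1cccc(Cl)c1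
Why: In this Prilezhaev epoxidation one equivalent of peracid should prefer the exposed isopropylidene alkene over the C5=C6 alkene, which is more shielded and slightly deactivated by the nearby carbonyl group, and the new stereocentre may stay racemic because it is excised in step 5.

**Step 4**
Reactants: 5 (5E)-8-(3,3-dimethyloxiran-2-yl)-6-methyloct-5-en-2-one
Product: 6 3-[(3E)-3,7-dimethylocta-3,7-dien-1-yl]-2,2-dimethyloxirane (racemic)
Conditions: Ph3PCH3Br (1.5 equiv), KOt-Bu (1.4 equiv), THF, 0 °C to rt
Reagents that add atoms: methyltriphenylphosphonium bromide, C[P+](c1ccccc1)(c1ccccc1)c1ccccc1.[Br-]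
Why: Wittig methylenation of a methyl ketone leaves a trisubstituted epoxide and an isolated alkene alone, and placing it here means that the ylide never meets an aldehyde or an enoate.

**Step 5**
Reactants: 6 3-[(3E)-3,7-dimethylocta-3,7-dien-1-yl]-2,2-dimethyloxirane
Product: 8 (4E)-4,8-dimethylnona-4,8-dienal, via vicinal diol 7 (not isolated)
Conditions: H5IO6 (1.2 equiv), THF/H2O, 0 °C
Reagents that add atoms: water, O
Why: Aqueous periodic acid hydrolyses the epoxide to the vicinal diol and cleaves it at once (Malaprade glycol cleavage), and in cold aqueous THF water capture should outrun cation–alkene cyclisation while the two unactivated alkenes are not oxidised.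

**Step 6**
Reactants: 9 methyl bis(2,2,2-trifluoroethyl)phosphonoacetate
Product: 10 methyl 2-[bis(2,2,2-trifluoroethoxy)phosphoryl]propanoate (racemic)
Conditions: NaH (1.0 equiv), THF, 0 °C; MeI (1.2 equiv), 0 °C to rt
Reagents that add atoms: iodomethane, CI
Why: C-alkylation of the stabilised phosphonoacetate anion with iodomethane is limited to one methyl group by using one equivalent of base, unreacted and doubly methylated material is removed by chromatography, and the new stereocentre is racemic and disappears in step 7.

**Step 7**
Reactants: 8 (4E)-4,8-dimethylnona-4,8-dienal; 10 methyl 2-[bis(2,2,2-trifluoroethoxy)phosphoryl]propanoate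
Product: 11 methyl (2Z,6E)-2,6,10-trimethylundeca-2,6,10-trienoate
Conditions: 10 (1.2 equiv), KN(SiMe3)2 (1.15 equiv), 18-crown-6 (3 equiv), THF, −78 °C; then 8
Reagents that add atoms: none
Why: In the Still–Gennari variant of the Horner–Wadsworth–Emmons reaction the electron-poor trifluoroethyl phosphonate and the crown-ether-separated potassium ion make elimination from the kinetic adduct faster than its reversal, which should give the (Z)-enoate, and aldehyde 8 offers no second carbonyl group.

**Step 8**
Reactants: 3 5-(tert-butyldimethylsilyloxy)-2-(hydroxymethyl)-3-methylphenol; 11 methyl (2Z,6E)-2,6,10-trimethylundeca-2,6,10-trienoate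
Product: 13 methyl (2Z,6E)-9-[(2R)-7-(tert-butyldimethylsilyloxy)-2,5-dimethyl-3,4-dihydro-2H-chromen-2-yl]-2,6-dimethylnona-2,6-dienoate, via o-quinone methide 12 (not isolated)
Conditions: IDPi [confined imidodiphosphorimidate from two homochiral 3,3'-bis[3,5-bis(trifluoromethyl)phenyl]-BINOL units, N-triflyl groups] (5 mol %, the enantiomer that gives (2R)-13), 5 Å molecular sieves, toluene, −20 °C; 11 (2 equiv, excess recovered), 3 added by syringe pump over 10 h; cold Et3N quench
Reagents that add atoms: none
Why: Proposed new method: the confined acid protonates the benzylic hydroxyl of 3, water leaves with the push of the para C7 silyloxy and ortho O1 donors, the o-quinone methide 12 stays hydrogen-bonded or protonated at O1 inside the chiral anion, and the =CH2 end of 11 (future C3) attacks C4 while O1 closes on the developing tertiary cation at C2 in one strongly asynchronous inverse-demand [4+2] event that hands the proton back to the catalyst. The closest known reaction types are chiral Brønsted acid catalysed [4+2] cycloadditions of o-quinone methides formed in situ with styrenes, enamides and enol ethers, the racemic thermal cycloaddition of o-quinone methides with 1,1-dialkyl alkenes, and confined-acid activation of unactivated 1,1-disubstituted alkenes, and what is new is an unactivated dialkyl alkene as the 2π partner under enantiocontrol. Ring B (O1–C2–C3–C4–C4a–C8a) closes in the cycloaddition mode with C3–C4 leading and O1–C2 following, which in the stepwise limit is capture of the C2 cation by the phenolic oxygen in a six-membered array. C2 is controlled by the catalyst alone: with O1 anchored to the anion, the alkene should enter the pocket with its small CH3 inward and the long chain pointing out of the mouth, so that one face is exposed. Regiochemistry follows from tertiary against primary cation character, the enoate is too electron-poor to serve this electron-poor oxadiene, the C3'=C4' alkene would have to bond through a substituted CH inside a narrow pocket whereas the terminal =CH2 is unhindered, and a C2 cation could reach C3'=C4' only through a four-membered ring or a five-membered ring with a secondary cation, so the chain and both alkene geometries should survive. Slow addition of 3 into excess 11 keeps 12 dilute so that Friedel–Crafts self-condensation with the electron-rich arene is held back, and the cold amine quench prevents acid reopening of O1–C2.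

**Step 9**
Reactants: 13 methyl (2Z,6E)-9-[(2R)-7-(tert-butyldimethylsilyloxy)-2,5-dimethyl-3,4-dihydro-2H-chromen-2-yl]-2,6-dimethylnona-2,6-dienoate
Product: 14 methyl (2Z,6E)-9-[(2R)-7-hydroxy-2,5-dimethyl-3,4-dihydro-2H-chromen-2-yl]-2,6-dimethylnona-2,6-dienoate (CNP0319148.1)
Conditions: n-Bu4NF (1.1 equiv), AcOH (1.1 equiv), THF, 0 °C
Reagents that add atoms: none
Why: Fluoride cleaves the aryl silyl ether through pentacoordinate silicon, the acetic acid buffer protonates the phenoxide so that the methyl ester and the (Z)-enoate are not attacked or isomerised, and C2 is not involved.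

**Compound list**
1 | 2,4-dihydroxy-6-methylbenzaldehyde | O=Cc1c(C)cc(O)cc1O | starting material
2 | 4-(tert-butyldimethylsilyloxy)-2-hydroxy-6-methylbenzaldehyde | O=Cc1c(C)cc(O[Si](C)(C)C(C)(C)C)cc1O | intermediate
3 | 5-(tert-butyldimethylsilyloxy)-2-(hydroxymethyl)-3-methylphenol | OCc1c(C)cc(O[Si](C)(C)C(C)(C)C)cc1O | intermediate
4 | (E)-geranylacetone, (5E)-6,10-dimethylundeca-5,9-dien-2-one | CC(C)=CCC/C(C)=C/CCC(C)=O | starting material
5 | (5E)-8-(3,3-dimethyloxiran-2-yl)-6-methyloct-5-en-2-one (racemic) | CC1(C)OC1CC/C(C)=C/CCC(C)=O | intermediate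
6 | 3-[(3E)-3,7-dimethylocta-3,7-dien-1-yl]-2,2-dimethyloxirane (racemic) | CC1(C)OC1CC/C(C)=C/CCC(C)=C | intermediate
7 | (6E)-2,6,10-trimethylundeca-6,10-diene-2,3-diol (racemic, not isolated) | CC(C)(O)C(O)CC/C(C)=C/CCC(C)=C | intermediate
8 | (4E)-4,8-dimethylnona-4,8-dienal | O=CCC/C(C)=C/CCC(C)=C | intermediate
9 | methyl bis(2,2,2-trifluoroethyl)phosphonoacetate | COC(=O)CP(=O)(OCC(F)(F)F)OCC(F)(F)F | starting material
10 | methyl 2-[bis(2,2,2-trifluoroethoxy)phosphoryl]propanoate (racemic) | COC(=O)C(C)P(=O)(OCC(F)(F)F)OCC(F)(F)F | intermediate
11 | methyl (2Z,6E)-2,6,10-trimethylundeca-2,6,10-trienoate | COC(=O)/C(C)=C\CC/C(C)=C/CCC(C)=C | intermediate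
12 | 3-(tert-butyldimethylsilyloxy)-5-methyl-6-methylidenecyclohexa-2,4-dien-1-one (o-quinone methide, not isolated) | C=C1C(C)=CC(O[Si](C)(C)C(C)(C)C)=CC1=O | intermediate
13 | methyl (2Z,6E)-9-[(2R)-7-(tert-butyldimethylsilyloxy)-2,5-dimethyl-3,4-dihydro-2H-chromen-2-yl]-2,6-dimethylnona-2,6-dienoate | COC(=O)/C(C)=C\CC/C(C)=C/CC[C@]1(C)CCc2c(C)cc(O[Si](C)(C)C(C)(C)C)cc2O1 | intermediate
14 | methyl (2Z,6E)-9-[(2R)-7-hydroxy-2,5-dimethyl-3,4-dihydro-2H-chromen-2-yl]-2,6-dimethylnona-2,6-dienoate | COC(=O)/C(C)=C\CC/C(C)=C/CC[C@]1(C)CCc2c(C)cc(O)cc2O1 | target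

Total step count: 9. Longest linear sequence: 6 steps (3, 4, 5, 7, 8, 9).

**Steps most likely to fail**

**1. Step 8 (new method).**

Several processes could defeat it:
- weak facial discrimination between the CH3 group and the CH2 chain at C2;
- Friedel–Crafts self-condensation of the o-quinone methide with the electron-rich arene, outrunning the weakly nucleophilic alkene;
- competing attack by the C3'=C4' alkene;
- acid-induced migration of the terminal double bond;
- silyl transfer away from the C7 oxygen;
- binding of the acid by the ester carbonyl.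

The fallback uses known chemistry only. It sets out from 2, also uses 10, and comes back at 13. C2 is set by an enantioselective Wacker-type oxypalladation, and the chain is attached afterwards by sp3–sp2 cross-coupling.

Chroman half. Aldehyde 2 is treated with Boc2O, i-Pr2NEt and catalytic DMAP (CH2Cl2, 0 °C) to give tert-butyl 5-(tert-butyldimethylsilyloxy)-2-formyl-3-methylphenyl carbonate F1. BH3·THF reduces this to tert-butyl 5-(tert-butyldimethylsilyloxy)-2-(hydroxymethyl)-3-methylphenyl carbonate F2. 2-Methylallylmagnesium chloride (2.5 equiv, THF, −78 °C to rt) deprotonates F2. The Boc group then migrates to the benzylic oxygen, tert-butyl carbonate is expelled, and the Grignard reagent adds 1,4 to the o-quinone methide 12 so formed. This gives 5-(tert-butyldimethylsilyloxy)-3-methyl-2-(3-methylbut-3-en-1-yl)phenol F3.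

A domino Wacker cyclisation and methoxycarbonylation follows: Pd(OCOCF3)2, Bn-BOXAX ligand [2,2'-bis(4-benzyloxazolin-2-yl)-1,1'-binaphthyl], p-benzoquinone, CO (1 atm), MeOH, rt. It closes ring B by 6-exo-trig oxypalladation. The resulting alkylpalladium species has no β-hydrogen and is intercepted by CO and methanol. With the ligand enantiomer that gives this sense, the product is methyl 2-[(2S)-7-(tert-butyldimethylsilyloxy)-2,5-dimethyl-3,4-dihydro-2H-chromen-2-yl]acetate F4. It has the same spatial arrangement as 13, and the descriptor changes only through the priority of the side chain.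

i-Bu2AlH (CH2Cl2, −78 to 0 °C) gives 2-[(2S)-7-(tert-butyldimethylsilyloxy)-2,5-dimethyl-3,4-dihydro-2H-chromen-2-yl]ethanol F5. I2, PPh3 and imidazole then give tert-butyl{[(2S)-2-(2-iodoethyl)-2,5-dimethyl-3,4-dihydro-2H-chromen-7-yl]oxy}dimethylsilane F6.

Chain half. Commercial 4-pentyn-1-ol (C#CCCCO) undergoes zirconium-catalysed carboalumination (AlMe3, Cp2ZrCl2, CH2Cl2) and iodinolysis (I2, THF) to give (4E)-5-iodo-4-methylpent-4-en-1-ol F7. Dess–Martin oxidation gives (4E)-5-iodo-4-methylpent-4-enal F8. Still–Gennari olefination with 10, under the conditions of step 7, gives methyl (2Z,6E)-7-iodo-2,6-dimethylhepta-2,6-dienoate F9.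

Coupling. Zinc insertion into F6 (Zn dust, LiCl, THF, 40 °C) gives {2-[(2S)-7-(tert-butyldimethylsilyloxy)-2,5-dimethyl-3,4-dihydro-2H-chromen-2-yl]ethyl}zinc iodide F10. Negishi coupling of F10 with F9 (PdCl2(dppf), THF, rt) forms C2'–C3' with retention of the (E)-geometry and delivers 13.

**2. Step 3.**

Site selectivity between the two trisubstituted alkenes may be incomplete. Attack at C5=C6 and double epoxidation would both erode throughput.

The fallback sets out from 4 and comes back at 5. It replaces peracid oxidation by terminal bromohydrin formation in an aqueous medium, where the folded chain exposes only the isopropylidene end to the bromonium source. NBS (1.05 equiv) in THF/H2O at 0 °C should give (5E)-9-bromo-10-hydroxy-6,10-dimethylundec-5-en-2-one F11. K2CO3 in MeOH closes F11 to epoxide 5.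

**3. Step 2.**

Three processes threaten this step:
- self-condensation of the very electron-rich benzylic alcohol on concentration, on silica or on storage;
- over-reduction through base-induced o-quinone methide formation;
- loss of the silyl group in the basic alcohol medium.

The fallback sets out from 2 and comes back at 3. It isolates and stores the material in a masked form in place of the free salicyl alcohol. After the borohydride reduction the neutral extract is not concentrated to dryness. It is condensed with phenylboronic acid (toluene, MgSO4, rt) to give tert-butyldimethyl[(5-methyl-2-phenyl-4H-1,3,2-benzodioxaborinin-7-yl)oxy]silane F12. In this cyclic boronate both the phenol and the benzylic hydroxyl are tied up, so it can be purified and kept. Just before step 8, transesterification with propane-1,3-diol (Et2O, rt) releases 3, which is freed from the boronic ester by trituration with pentane and used at once.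

**Further compounds**
F1 | step 8 | tert-butyl 5-(tert-butyldimethylsilyloxy)-2-formyl-3-methylphenyl carbonate | O=Cc1c(C)cc(O[Si](C)(C)C(C)(C)C)cc1OC(=O)OC(C)(C)C
F2 | step 8 | tert-butyl 5-(tert-butyldimethylsilyloxy)-2-(hydroxymethyl)-3-methylphenyl carbonate | OCc1c(C)cc(O[Si](C)(C)C(C)(C)C)cc1OC(=O)OC(C)(C)C
F3 | step 8 | 5-(tert-butyldimethylsilyloxy)-3-methyl-2-(3-methylbut-3-en-1-yl)phenol | C=C(C)CCc1c(C)cc(O[Si](C)(C)C(C)(C)C)cc1O
F4 | step 8 | methyl 2-[(2S)-7-(tert-butyldimethylsilyloxy)-2,5-dimethyl-3,4-dihydro-2H-chromen-2-yl]acetate | COC(=O)C[C@]1(C)CCc2c(C)cc(O[Si](C)(C)C(C)(C)C)cc2O1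
F5 | step 8 | 2-[(2S)-7-(tert-butyldimethylsilyloxy)-2,5-dimethyl-3,4-dihydro-2H-chromen-2-yl]ethanol | OCC[C@]1(C)CCc2c(C)cc(O[Si](C)(C)C(C)(C)C)cc2O1
F6 | step 8 | tert-butyl{[(2S)-2-(2-iodoethyl)-2,5-dimethyl-3,4-dihydro-2H-chromen-7-yl]oxy}dimethylsilane | ICC[C@]1(C)CCc2c(C)cc(O[Si](C)(C)C(C)(C)C)cc2O1
F7 | step 8 | (4E)-5-iodo-4-methylpent-4-en-1-ol | OCCC/C(C)=C/I
F8 | step 8 | (4E)-5-iodo-4-methylpent-4-enal | O=CCC/C(C)=C/I
F9 | step 8 | methyl (2Z,6E)-7-iodo-2,6-dimethylhepta-2,6-dienoate | COC(=O)/C(C)=C\CC/C(C)=C/I
F10 | step 8 | {2-[(2S)-7-(tert-butyldimethylsilyloxy)-2,5-dimethyl-3,4-dihydro-2H-chromen-2-yl]ethyl}zinc iodide | I[Zn]CC[C@]1(C)CCc2c(C)cc(O[Si](C)(C)C(C)(C)C)cc2O1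
F11 | step 3 | (5E)-9-bromo-10-hydroxy-6,10-dimethylundec-5-en-2-one (racemic) | CC(C)(O)C(Br)CC/C(C)=C/CCC(C)=O
F12 | step 2 | tert-butyldimethyl[(5-methyl-2-phenyl-4H-1,3,2-benzodioxaborinin-7-yl)oxy]silane | Cc1cc(O[Si](C)(C)C(C)(C)C)cc2OB(c3ccccc3)OCc12
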